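The route rests on cutting the C3–C3a bond of the oxindole lactam ring together with the exocyclic CH2–C6 (pyrazine) bond, which returns an acrylanilide and a bromopyrazine. The key step, a nickel-catalysed reductive cyclisation/cross-coupling, closes the five-membered ring at C3–C3a, attaches the pyrazine and sets C3 in one operation. It exploits two features. C3 and its CH2 neighbour carry C3a and pyrazine C6, the imprint of an alkene 1,2-diarylation. The C7 prenyl group ortho to N1 makes the N1–C7a bond of the N-substituted 2-bromoanilide a stable chirality axis, set by atroposelective N-allylation and transferred to C3 during ring closure.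

Key step: step 8

Assumption: the axis descriptor of 7 and 8 is carried in the name, because line notation has no symbol for an N–aryl axis.
Assumption: the (P)-axis to (S)-C3 correlation follows the usual transfer model (aryl cis to the acyl group, s-cis acryloyl, bond formation on the alkene face turned toward the C–Br carbon); if it proves reversed, the antipodal phase-transfer catalyst is used in step 3.
Assumption: the tertiary C3–H centre is treated as configurationally stable under neutral and acidic conditions and labile to base, so no basic step follows step 8.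
Assumption: 1, 2 and 9 are taken as purchasable.

Step 1
Reactants: 1 2-bromo-6-iodoaniline; 2 tributyl(3-methylbut-2-en-1-yl)stannane
Product: 3 2-bromo-6-(3-methylbut-2-en-1-yl)aniline
Conditions: Pd(PPh3)4 (5 mol %), DMF, 80 °C
Reagents that add atoms: tributyl(3-methylbut-2-en-1-yl)stannane, CCCC[Sn](CCCC)(CCCC)CC=C(C)C
Why: Stille coupling, in which zerovalent palladium inserts into C–I far faster than into C–Br and the prenylstannane should transfer through its α-carbon to give the linear prenyl arene with the bromide kept for step 8.

Step 2
Reactants: 3 2-bromo-6-(3-methylbut-2-en-1-yl)aniline; 4 acryloyl chloride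
Product: 5 N-[2-bromo-6-(3-methylbut-2-en-1-yl)phenyl]prop-2-enamide
Conditions: Et3N, CH2Cl2, 0 °C
Reagents that add atoms: acryloyl chloride, C=CC(=O)Cl
Why: N-acylation of the aniline by the acid chloride, where the hindered, weakly nucleophilic nitrogen should acylate once and not add to the acrylamide.

Step 3
Reactants: 5 N-[2-bromo-6-(3-methylbut-2-en-1-yl)phenyl]prop-2-enamide; 6 allyl bromide
Product: 7 (P)-N-allyl-N-[2-bromo-6-(3-methylbut-2-en-1-yl)phenyl]prop-2-enamide
Conditions: chiral C2-symmetric binaphthyl-derived spiro quaternary ammonium bromide (3 mol %), solid KOH, toluene, −20 °C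
Reagents that add atoms: allyl bromide, C=CCBr
Why: Atroposelective N-alkylation under chiral phase-transfer catalysis, a known route to axially chiral ortho-haloanilides, in which the chiral ammonium amidate ion pair is allylated with the Br and CH2 ortho groups differentiated, creating the N–aryl axis (no stereocentre) that the two ortho substituents keep from turning at room temperature.

Step 4
Reactants: 7 (P)-N-allyl-N-[2-bromo-6-(3-methylbut-2-en-1-yl)phenyl]prop-2-enamide
Product: 8 (P)-N-[2-bromo-6-(3-methylbut-2-en-1-yl)phenyl]-N-[(E)-prop-1-en-1-yl]prop-2-enamide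
Conditions: [Ir(cod)(PMePh2)2]PF6 (3 mol %, activated with H2, then degassed), THF, 25 °C
Reagents that add atoms: none
Why: Metal hydride-catalysed allyl to prop-1-enyl isomerisation, which should take only the monosubstituted N-allyl alkene (not the trisubstituted prenyl alkene or the conjugated acrylamide), removes a competing 5-exo acceptor for step 8, makes the N-substituent acid-labile, and at 25 °C leaves the axis intact.

Step 5
Reactants: 9 5-bromo-3-methylpyrazin-2(1H)-one; 10 4-methoxybenzyl chloride
Product: 11 5-bromo-2-[(4-methoxybenzyl)oxy]-3-methylpyrazine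
Conditions: Ag2CO3 (0.6 equiv), toluene, 60 °C, dark
Reagents that add atoms: 4-methoxybenzyl chloride, COc1ccc(CCl)cc1
Why: Silver-salt alkylation of the ambident pyrazinone, which directs the benzyl group to oxygen and gives the lactim ether that masks the C2=O/N1–H unit.

Step 6
Reactants: 11 5-bromo-2-[(4-methoxybenzyl)oxy]-3-methylpyrazine; 12 sodium methoxide
Product: 13 5-methoxy-2-[(4-methoxybenzyl)oxy]-3-methylpyrazine
Conditions: CuI (10 mol %), 1,10-phenanthroline (20 mol %), MeOH–toluene, 90 °C
Reagents that add atoms: sodium methoxide, C[O-].[Na+]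
Why: Ullmann-type copper-catalysed C–O coupling (with SNAr as a background path) should replace the C5 bromide, the only good leaving group on the ring, by methoxide.

Step 7
Reactants: 13 5-methoxy-2-[(4-methoxybenzyl)oxy]-3-methylpyrazine; 14 1,2-dibromo-1,1,2,2-tetrachloroethane
Product: 16 2-bromo-3-methoxy-6-[(4-methoxybenzyl)oxy]-5-methylpyrazine, via pyrazin-2-ylmagnesium chloride 15 (not isolated)
Conditions: TMPMgCl·LiCl (1.2 equiv), THF, −40 °C; then 14, −40 to 20 °C
Reagents that add atoms: 1,2-dibromo-1,1,2,2-tetrachloroethane, BrC(Cl)(Cl)C(Cl)(Cl)Br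
Why: Directed magnesiation with the hindered amide base at the only ring C–H, which is ortho to OMe and α to N, followed by bromine transfer from the polyhaloethane.

Step 8
Reactants: 8 (P)-N-[2-bromo-6-(3-methylbut-2-en-1-yl)phenyl]-N-[(E)-prop-1-en-1-yl]prop-2-enamide; 16 2-bromo-3-methoxy-6-[(4-methoxybenzyl)oxy]-5-methylpyrazine
Product: 17 (3S)-3-({3-methoxy-6-[(4-methoxybenzyl)oxy]-5-methylpyrazin-2-yl}methyl)-7-(3-methylbut-2-en-1-yl)-1-[(E)-prop-1-en-1-yl]-1,3-dihydro-2H-indol-2-one
Conditions: NiBr2·glyme (10 mol %), 4,4'-di-tert-butyl-2,2'-bipyridine (12 mol %), Zn powder (3 equiv), 16 (1.5 equiv), DMA, 20 °C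
Reagents that add atoms: none
Why: Proposed new method: zerovalent nickel should insert into the C–Br bond of 8, the aryl–nickel then adds across the acrylamide C=C in a migratory insertion (aryl carbon to the internal alkene carbon) that forms C3–C3a, and the primary alkyl–nickel so formed, after reduction by Zn, takes up bromopyrazine 16 and forms the CH2–C6 bond by reductive elimination. The closest known reaction types are the nickel-catalysed reductive diarylation of N-(2-bromoaryl)methacrylamides with (hetero)aryl bromides (domino cyclisation/cross-coupling, shown for 1,1-disubstituted alkenes giving quaternary C3) and the radical and Mizoroki–Heck cyclisations of axially chiral ortho-haloacrylanilides with axis-to-centre chirality transfer, whereas their combination on an α-unsubstituted acrylamide giving a tertiary C3–H centre is untested. The single ring closed is the lactam ring, in the 5-exo-trig mode. The new C3 stereocentre is controlled by the N1–C7a axis of 8, because the aryl ring stands perpendicular to the amide plane with the metalated carbon held over one face of the s-cis acrylamide, so that bond formation on that face should turn (P)-8 into (S)-17 and an achiral ligand suffices. The step needs cyclisation before any intermolecular coupling (secured by the tertiary anilide, whose aryl group lies cis to the acryloyl group, and by a modest excess of 16), 5-exo closure in preference to 6-endo closure or attack on the N-substituent (secured by the short amide tether and by the N-propenyl group, which offers only a 4-exo or 5-endo path), and capture of the alkyl–nickel before β-hydride loss of the C3–H (slow for nickel with a bipyridine ligand). The room-temperature, base-free reductive conditions are chosen so that neither the axis before closure nor the acidic C3–H after it is scrambled.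

Step 9
Reactants: 17 (3S)-3-({3-methoxy-6-[(4-methoxybenzyl)oxy]-5-methylpyrazin-2-yl}methyl)-7-(3-methylbut-2-en-1-yl)-1-[(E)-prop-1-en-1-yl]-1,3-dihydro-2H-indol-2-one
Product: 18 astepyrazinol B, (3S)-3-[(3-methoxy-5-methyl-6-oxo-1,6-dihydropyrazin-2-yl)methyl]-7-(3-methylbut-2-en-1-yl)-1,3-dihydro-2H-indol-2-one
Conditions: 2 M aq. HCl–THF (1:3), 40 °C
Reagents that add atoms: none
Why: Acid hydrolysis of the N-(prop-1-enyl) enamide (C-protonation, water addition, loss of propanal) together with acidolysis of the 4-methoxybenzyl lactim ether; dilute acid should spare the prenyl alkene and the C5 methyl ether, and the absence of base keeps the C3–H centre from epimerising.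

Compound list
1 | 2-bromo-6-iodoaniline | Nc1c(Br)cccc1I | starting material
2 | tributyl(3-methylbut-2-en-1-yl)stannane | CCCC[Sn](CCCC)(CCCC)CC=C(C)C | starting material
3 | 2-bromo-6-(3-methylbut-2-en-1-yl)aniline | Nc1c(Br)cccc1CC=C(C)C | intermediate
4 | acryloyl chloride | C=CC(=O)Cl | starting material
5 | N-[2-bromo-6-(3-methylbut-2-en-1-yl)phenyl]prop-2-enamide | C=CC(=O)Nc1c(Br)cccc1CC=C(C)C | intermediate
6 | allyl bromide | C=CCBr | starting material
7 | (P)-N-allyl-N-[2-bromo-6-(3-methylbut-2-en-1-yl)phenyl]prop-2-enamide (N–aryl axis P, equal to aS) | C=CCN(C(=O)C=C)c1c(Br)cccc1CC=C(C)C | intermediate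
8 | (P)-N-[2-bromo-6-(3-methylbut-2-en-1-yl)phenyl]-N-[(E)-prop-1-en-1-yl]prop-2-enamide (N–aryl axis P) | C/C=C/N(C(=O)C=C)c1c(Br)cccc1CC=C(C)C | intermediate
9 | 5-bromo-3-methylpyrazin-2(1H)-one | Cc1nc(Br)c[nH]c1=O | starting material
10 | 4-methoxybenzyl chloride | COc1ccc(CCl)cc1 | starting material
11 | 5-bromo-2-[(4-methoxybenzyl)oxy]-3-methylpyrazine | Cc1nc(Br)cnc1OCc1ccc(OC)cc1 | intermediate
12 | sodium methoxide | C[O-].[Na+] | starting material
13 | 5-methoxy-2-[(4-methoxybenzyl)oxy]-3-methylpyrazine | COc1cnc(OCc2ccc(OC)cc2)c(C)n1 | intermediate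
14 | 1,2-dibromo-1,1,2,2-tetrachloroethane | BrC(Cl)(Cl)C(Cl)(Cl)Br | starting material
15 | {3-methoxy-6-[(4-methoxybenzyl)oxy]-5-methylpyrazin-2-yl}magnesium chloride (LiCl complex) | COc1nc(C)c(OCc2ccc(OC)cc2)nc1[Mg]Cl | intermediate
16 | 2-bromo-3-methoxy-6-[(4-methoxybenzyl)oxy]-5-methylpyrazine | COc1nc(C)c(OCc2ccc(OC)cc2)nc1Br | intermediate
17 | (3S)-3-({3-methoxy-6-[(4-methoxybenzyl)oxy]-5-methylpyrazin-2-yl}methyl)-7-(3-methylbut-2-en-1-yl)-1-[(E)-prop-1-en-1-yl]-1,3-dihydro-2H-indol-2-one | COc1nc(C)c(OCc2ccc(OC)cc2)nc1C[C@@H]1C(=O)N(/C=C/C)c2c(CC=C(C)C)cccc21 | intermediate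
18 | astepyrazinol B, (3S)-3-[(3-methoxy-5-methyl-6-oxo-1,6-dihydropyrazin-2-yl)methyl]-7-(3-methylbut-2-en-1-yl)-1,3-dihydro-2H-indol-2-one | COc1nc(C)c(=O)[nH]c1C[C@@H]1C(=O)Nc2c(CC=C(C)C)cccc21 | target

Total step count: 9. Longest linear sequence: 6 steps (steps 1, 2, 3, 4, 8, 9); the pyrazine branch (steps 5, 6, 7) joins at step 8.

Steps most likely to fail

Step 8 (proposed new method). The alkyl–nickel may lose the C3–H by β-hydride elimination, cross-coupling with 16 may lag behind simple reduction, or the axis may not be transferred faithfully through the organonickel pathway. The fallback uses known chemistry, a radical cyclisation of an axially chiral ortho-haloacrylanilide with chirality transfer; it sets out from 16 and 3 and comes back at 17. Mizoroki–Heck coupling of 16 with acrylic acid (Pd(OAc)2, P(o-tol)3, Et3N, DMF, 90 °C) would give (E)-3-{3-methoxy-6-[(4-methoxybenzyl)oxy]-5-methylpyrazin-2-yl}prop-2-enoic acid F1. Activation with 1-chloro-N,N,2-trimethylprop-1-en-1-amine and acylation of 3 (pyridine, CH2Cl2) would give the secondary (E)-acrylanilide F2. Atroposelective allylation as in step 3 would give the (P)-N-allyl anilide F3, and isomerisation as in step 4 the (P)-N-(prop-1-enyl) anilide F4. Treatment with (Me3Si)3SiH and Et3B/air in toluene at 20 °C would then generate the aryl radical, which should close C3–C3a by 5-exo-trig attack on the alkene face fixed by the axis faster than the axis can turn; the pyrazine-stabilised exocyclic radical is reduced by the silane to give 17.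

Step 3. The chiral ion pair may discriminate poorly between the Br and CH2 ortho groups, so that the axis is formed with low enantiomeric purity. The fallback replaces phase-transfer alkylation by palladium-catalysed asymmetric allylic substitution; it sets out from 5 and comes back at 7. With allyl acetate, [Pd(allyl)Cl]2, a C2-symmetric trans-1,2-diaminocyclohexane-derived bis(2-diphenylphosphinobenzamide) ligand and NaH in THF at −20 °C, the anilide anion would attack the chiral π-allyl complex and the axis would be set in the C–N bond-forming event. No compound outside the list arises (F0).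

Step 7. The amide base may deprotonate the C3 methyl group laterally, or the benzylic CH2 of the 4-methoxybenzyl ether, instead of the ring C–H. The fallback uses N-oxide activation; it sets out from 13 and comes back at 16. mCPBA (CH2Cl2, 0 °C) should oxidise the less hindered N1 (flanked by C6–H) to give 5-methoxy-2-[(4-methoxybenzyl)oxy]-3-methylpyrazine 1-oxide F5. O-activation with Ts2O in the presence of Bu4NBr (CH2Cl2, 0 to 20 °C) would then deliver bromide to C6 with loss of the sulfonate, giving 16.

Further compounds
F1 | step 8 | (E)-3-{3-methoxy-6-[(4-methoxybenzyl)oxy]-5-methylpyrazin-2-yl}prop-2-enoic acid | COc1nc(C)c(OCc2ccc(OC)cc2)nc1/C=C/C(=O)O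
F2 | step 8 | (E)-N-[2-bromo-6-(3-methylbut-2-en-1-yl)phenyl]-3-{3-methoxy-6-[(4-methoxybenzyl)oxy]-5-methylpyrazin-2-yl}prop-2-enamide | COc1nc(C)c(OCc2ccc(OC)cc2)nc1/C=C/C(=O)Nc1c(Br)cccc1CC=C(C)C
F3 | step 8 | (P)-(E)-N-allyl-N-[2-bromo-6-(3-methylbut-2-en-1-yl)phenyl]-3-{3-methoxy-6-[(4-methoxybenzyl)oxy]-5-methylpyrazin-2-yl}prop-2-enamide | COc1nc(C)c(OCc2ccc(OC)cc2)nc1/C=C/C(=O)N(CC=C)c1c(Br)cccc1CC=C(C)C
F4 | step 8 | (P)-(E)-N-[2-bromo-6-(3-methylbut-2-en-1-yl)phenyl]-3-{3-methoxy-6-[(4-methoxybenzyl)oxy]-5-methylpyrazin-2-yl}-N-[(E)-prop-1-en-1-yl]prop-2-enamide | COc1nc(C)c(OCc2ccc(OC)cc2)nc1/C=C/C(=O)N(/C=C/C)c1c(Br)cccc1CC=C(C)C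
F0 | step 3 | none | none
F5 | step 7 | 5-methoxy-2-[(4-methoxybenzyl)oxy]-3-methylpyrazine 1-oxide | COc1c[n+]([O-])c(OCc2ccc(OC)cc2)c(C)n1
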